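The seven-membered ring is cut at C9–C10, and the C4(OH)–C5H–C6(OH)–C7H–C11(OH) array is read as a C6 ketone flanked by two enone double bonds. Ring-closing metathesis of a trienone joins the isopropenyl carbon C10 of an (R)-limonene-derived cyclopentene (ring A, C1 already set) to the allyl terminus C9 of a dihydroxyacetone-derived fragment and so closes the seven-membered ring onto ring A. It exploits the fact that the C10 methyl carbinol is a latent trisubstituted C9=C10 olefin of that ring. The resulting cross-conjugated dienone then takes up both β-hydroxyls and H-5 and H-7 by two-directional epoxidation and reductive opening.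

Key step: step 7

Remark: commercial (+)-limonene 1,2-oxide is taken as the cis/trans mixture of the (4R) series; both diastereomers converge in step 1. Guaiane numbering is used for the bicyclic compounds (ring A = C1–C5; seven-membered ring = C1, C5–C10; C11 on C7 carries C12 and C13; C14 on C10; C15 on C4). α denotes the face that carries H-1.

Step 1
Reactants: 1 (4R)-limonene 1,2-oxide
Product: 2 (3R)-6-oxo-3-(prop-1-en-2-yl)heptanal
Conditions: H5IO6, THF/H2O, 0 °C to rt
Reagents that add atoms: water, O
Why: Periodic acid should hydrolyse the epoxide to the glycol and cleave it (Malaprade-type oxidative cleavage), both epoxide diastereomers converging while the limonene stereocentre (later C1) is untouched.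

Step 2
Reactants: 2 (3R)-6-oxo-3-(prop-1-en-2-yl)heptanal
Product: 3 (5S)-2-methyl-5-(prop-1-en-2-yl)cyclopent-1-ene-1-carbaldehyde
Conditions: piperidine (cat.), AcOH (cat.), benzene, 80 °C
Reagents that add atoms: none
Why: Intramolecular aldol condensation through the aldehyde enamine onto the methyl ketone should close ring A as the tetrasubstituted enal without touching the stereocentre.

Step 3
Reactants: 4 2,2-dimethyl-1,3-dioxan-5-one
Product: 5 5-(dibromomethylidene)-2,2-dimethyl-1,3-dioxane
Conditions: CBr4, PPh3, CH2Cl2, 0 °C to rt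
Reagents that add atoms: carbon tetrabromide, BrC(Br)(Br)Br
Why: Ramirez dibromo-olefination of the activated, unhindered ketone by the ylide formed in situ should give the gem-dibromo olefin, whose carbon becomes C7; no stereocentre is formed.

Step 4
Reactants: 5 5-(dibromomethylidene)-2,2-dimethyl-1,3-dioxane
Product: 6 5-(1-bromobut-3-en-1-ylidene)-2,2-dimethyl-1,3-dioxane
Conditions: allyltributylstannane, Pd2(dba)3 (cat.), tri(2-furyl)phosphine, toluene, 80 °C
Reagents that add atoms: allyltributylstannane, C=CC[Sn](CCCC)(CCCC)CCCC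
Why: Stille coupling should stop after one allylation because the remaining C–Br bond sits on a tetrasubstituted, hindered olefin, and the two identical dioxane arms remove any olefin-geometry issue.

Step 5
Reactants: 6 5-(1-bromobut-3-en-1-ylidene)-2,2-dimethyl-1,3-dioxane; 3 (5S)-2-methyl-5-(prop-1-en-2-yl)cyclopent-1-ene-1-carbaldehyde
Product: 8 bis-allylic alcohol 2-(2,2-dimethyl-1,3-dioxan-5-ylidene)-1-[(5S)-2-methyl-5-(prop-1-en-2-yl)cyclopent-1-en-1-yl]pent-4-en-1-ol, via vinyllithium 7 (not isolated)
Conditions: t-BuLi (2 equiv), THF, −78 °C; then 3, −78 °C; H2O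
Reagents that add atoms: none
Why: Bromine–lithium exchange followed by 1,2-addition of the alkenyllithium to the enal should forge the C6–C7 bond, the new carbinol centre being of no consequence because it is oxidised in the next step.

Step 6
Reactants: 8 bis-allylic alcohol
Product: 9 trienone 2-(2,2-dimethyl-1,3-dioxan-5-ylidene)-1-[(5S)-2-methyl-5-(prop-1-en-2-yl)cyclopent-1-en-1-yl]pent-4-en-1-one
Conditions: Dess–Martin periodinane, NaHCO3, CH2Cl2, rt
Reagents that add atoms: none
Why: Dess–Martin oxidation under buffered conditions should give the cross-conjugated dienone while sparing the acetonide and the skipped diene.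

Step 7
Reactants: 9 trienone
Product: 10 (1S)-12,13-(isopropylidenedioxy)guaia-4,7(11),9-trien-6-one
Conditions: second-generation Grubbs catalyst (cat.), 1,4-benzoquinone (cat.), toluene, high dilution, 80 °C
Reagents that add atoms: none
Why: Ring-closing olefin metathesis by the metallacyclobutane sequence of [2+2] cycloaddition and cycloreversion: the ruthenium alkylidene should load onto the monosubstituted allyl terminus (C9), add across the 1,1-disubstituted isopropenyl olefin and release the trisubstituted C9=C10 double bond with loss of ethene. The closest known reaction type is the ring-closing metathesis of an allyl group with an isopropenyl group to a methylcycloheptene in hydroazulene synthesis. The seven-membered ring (C1, C5, C6, C7, C8, C9, C10) is closed through the new C9=C10 bond onto the existing cyclopentene ring A, so it is the last ring of the carbon skeleton to form. No stereocentre is created, and C1 from limonene is not epimerisable under these neutral conditions. The step needs chemoselectivity for the two least substituted olefins and freedom from isomerisation of the skipped diene: the enone olefins C4=C5 and C7=C11 are tetrasubstituted and electron-poor and therefore inert, benzoquinone suppresses ruthenium hydride isomerisation and high dilution suppresses dimerisation. The cross-conjugated dienone can also place C7 and C1 on the same side of the C6 carbonyl, which brings the two reacting olefins within reach.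

Step 8
Reactants: 10 (1S)-12,13-(isopropylidenedioxy)guaia-4,7(11),9-trien-6-one
Product: 11 4α,5α:7,11-diepoxy-12,13-(isopropylidenedioxy)-1αH-guai-9-en-6-one
Conditions: 30% H2O2, aq. NaOH (cat.), MeOH, 0 °C to rt
Reagents that add atoms: hydrogen peroxide, OO
Why: Weitz–Scheffer nucleophilic epoxidation should convert both enone olefins and leave the isolated C9=C10 olefin, the C4–C5 epoxide closing on the α face anti to the C1–C10 bond, while the C7 configuration is irrelevant because C7 is later re-formed from an enolate.

Step 9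
Reactants: 11 4α,5α:7,11-diepoxy-12,13-(isopropylidenedioxy)-1αH-guai-9-en-6-one
Product: 13 4α,5α:7,11-diepoxy-10α-hydroxy-12,13-(isopropylidenedioxy)-1αH-guaian-6-one, via tertiary hydroperoxide 12 (not isolated)
Conditions: Co(acac)2 (cat.), PhSiH3, O2 (1 atm), THF, rt; then PPh3
Reagents that add atoms: dioxygen, O=O
Why: Mukaiyama hydration (Markovnikov hydrogen-atom transfer to the only olefin) should give the tertiary C10 radical, which O2 captures on the convex α face anti to ring A, placing 10-OH cis to H-1.

Step 10
Reactants: 13 4α,5α:7,11-diepoxy-10α-hydroxy-12,13-(isopropylidenedioxy)-1αH-guaian-6-one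
Product: 14 4α,10α,11-trihydroxy-12,13-(isopropylidenedioxy)-1αH,5αH,7αH-guaian-6-one
Conditions: SmI2 (5 equiv), THF/MeOH, −78 °C
Reagents that add atoms: none
Why: Single-electron reduction of the bis(α,β-epoxy) ketone by divalent samarium should cleave both α-C–O bonds to samarium enolates, and kinetic protonation of each by methanol from the open α face (the β face carries 4-Me, 10-Me and ring A) sets H-5 and H-7 cis to H-1.

Step 11
Reactants: 14 4α,10α,11-trihydroxy-12,13-(isopropylidenedioxy)-1αH,5αH,7αH-guaian-6-one
Product: 15 12,13-(isopropylidenedioxy)-1αH,5αH,7αH-guaiane-4α,6α,10α,11-tetraol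
Conditions: Li, liquid NH3/THF, t-BuOH, −78 °C; then NH4Cl
Reagents that add atoms: none
Why: Dissolving-metal (electron-transfer) reduction should give the thermodynamically favoured pseudo-equatorial 6α-carbinol, trans to the β-oriented substituents on C5 and C7, whereas a hydride reagent attacking the open α face would give the 6β-epimer.

Step 12
Reactants: 15 12,13-(isopropylidenedioxy)-1αH,5αH,7αH-guaiane-4α,6α,10α,11-tetraol
Product: 16 1αH,5αH,7αH-guaiane-4α,6α,10α,11,12,13-hexaol
Conditions: 80% aq. AcOH, rt
Reagents that add atoms: none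
Why: Acid-catalysed acetal hydrolysis should free the two primary hydroxyls without dehydrating the tertiary carbinols at room temperature.

Step 13
Reactants: 16 1αH,5αH,7αH-guaiane-4α,6α,10α,11,12,13-hexaol
Product: 17 target 12,13-diacetoxy-1αH,5αH,7αH-guaiane-4α,6α,10α,11-tetraol
Conditions: AcCl (2 equiv), 2,4,6-collidine, CH2Cl2, −78 °C
Reagents that add atoms: acetyl chloride, CC(=O)Cl
Why: Low-temperature acylation with acetyl chloride and collidine is selective for primary hydroxyls, so both CH2OH groups should be acetylated while the flanked secondary 6-OH and the three tertiary hydroxyls stay free.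

Compound list
1 | (4R)-limonene 1,2-oxide, commercial cis/trans mixture | CC1(O2)C2C[C@@H](CC1)C(C)=C | starting material
2 | (3R)-6-oxo-3-(prop-1-en-2-yl)heptanal | O=CC[C@@H](CCC(C)=O)C(C)=C | intermediate
3 | (5S)-2-methyl-5-(prop-1-en-2-yl)cyclopent-1-ene-1-carbaldehyde | CC1=C(C=O)[C@@H](CC1)C(C)=C | intermediate
4 | 2,2-dimethyl-1,3-dioxan-5-one | CC1(C)OCC(=O)CO1 | starting material
5 | 5-(dibromomethylidene)-2,2-dimethyl-1,3-dioxane | CC1(C)OCC(CO1)=C(Br)Br | intermediate
6 | 5-(1-bromobut-3-en-1-ylidene)-2,2-dimethyl-1,3-dioxane | CC1(C)OCC(CO1)=C(Br)CC=C | intermediate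
7 | [1-(2,2-dimethyl-1,3-dioxan-5-ylidene)but-3-en-1-yl]lithium | CC1(C)OCC(CO1)=C([Li])CC=C | intermediate (not isolated)
8 | 2-(2,2-dimethyl-1,3-dioxan-5-ylidene)-1-[(5S)-2-methyl-5-(prop-1-en-2-yl)cyclopent-1-en-1-yl]pent-4-en-1-ol, both carbinol epimers | CC1(C)OCC(CO1)=C(CC=C)C(O)C2=C(C)CC[C@H]2C(C)=C | intermediate
9 | 2-(2,2-dimethyl-1,3-dioxan-5-ylidene)-1-[(5S)-2-methyl-5-(prop-1-en-2-yl)cyclopent-1-en-1-yl]pent-4-en-1-one | CC1(C)OCC(CO1)=C(CC=C)C(=O)C2=C(C)CC[C@H]2C(C)=C | intermediate
10 | (1S)-12,13-(isopropylidenedioxy)guaia-4,7(11),9-trien-6-one | CC1(C)OCC(CO1)=C2CC=C(C)[C@@H]3CCC(C)=C3C2=O | intermediate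
11 | 4α,5α:7,11-diepoxy-12,13-(isopropylidenedioxy)-1αH-guai-9-en-6-one, both C7 epimers | CC1(C)OCC2(CO1)OC23CC=C(C)[C@@H]4CC[C@@]5(C)O[C@@]45C3=O | intermediate
12 | 4α,5α:7,11-diepoxy-10α-hydroperoxy-12,13-(isopropylidenedioxy)-1αH-guaian-6-one | CC1(C)OCC2(CO1)OC23CC[C@@](C)(OO)[C@@H]4CC[C@@]5(C)O[C@@]45C3=O | intermediate (not isolated)
13 | 4α,5α:7,11-diepoxy-10α-hydroxy-12,13-(isopropylidenedioxy)-1αH-guaian-6-one, both C7 epimers | CC1(C)OCC2(CO1)OC23CC[C@@](C)(O)[C@@H]4CC[C@@]5(C)O[C@@]45C3=O | intermediate
14 | 4α,10α,11-trihydroxy-12,13-(isopropylidenedioxy)-1αH,5αH,7αH-guaian-6-one | CC1(C)OCC(O)(CO1)[C@@H]2CC[C@@](C)(O)[C@@H]3CC[C@@](C)(O)[C@@H]3C2=O | intermediate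
15 | 12,13-(isopropylidenedioxy)-1αH,5αH,7αH-guaiane-4α,6α,10α,11-tetraol | CC1(C)OCC(O)(CO1)[C@@H]2CC[C@@](C)(O)[C@@H]3CC[C@@](C)(O)[C@@H]3[C@H]2O | intermediate
16 | 1αH,5αH,7αH-guaiane-4α,6α,10α,11,12,13-hexaol | OCC(O)(CO)[C@@H]1CC[C@@](C)(O)[C@@H]2CC[C@@](C)(O)[C@@H]2[C@H]1O | intermediate
17 | 12,13-diacetoxy-1αH,5αH,7αH-guaiane-4α,6α,10α,11-tetraol, (1R,4R,5S,6S,7R,10R), CNP0179913.1 | CC(=O)OCC(O)(COC(C)=O)[C@@H]1CC[C@@](C)(O)[C@@H]2CC[C@@](C)(O)[C@@H]2[C@H]1O | target

Total step count: 13. Longest linear sequence: 11 steps (steps 1, 2 and 5–13 from 1; equally steps 3–13 from 4).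

Steps most likely to fail

Step 10. Protonation of the two samarium enolates may show poor facial selectivity at C5 or C7, or the β-alkoxy ketone may fragment by retro-aldol. The fallback sets out from 13 and replaces enolate protonation by radical hydrogen-atom transfer. Luche reduction (NaBH4, CeCl3·7H2O, MeOH) would give bis-epoxy alcohol F1, whose C6 configuration does not matter. Titanocene chloride made from Cp2TiCl2 and Zn (trivalent titanium), with 1,4-cyclohexadiene, would open both 2,3-epoxy alcohol units homolytically at C5 and C7 to the 1,3-diols. The tertiary radicals would take hydrogen from the diene on the open α face, giving tetraol acetonide F2 as C6 epimers. Dess–Martin oxidation of the only secondary hydroxyl would return to the route at 14.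

Step 8. Hydroperoxide attack at the two fully substituted β-carbons may be slow or incomplete, and the α-face preference at C4–C5 may be poor. The fallback sets out from 10 and switches to electrophilic, hydroxyl-directed epoxidation. Luche reduction would give bis-allylic alcohol F3. VO(acac)2 with t-BuOOH would epoxidise both allylic olefins through the vanadate ester, much faster than the remote C9=C10 olefin and again on the α face of ring A, to give bis-epoxy alcohol F4. Dess–Martin oxidation would return to the route at 11.

Step 9. Capture of the planar C10 radical by O2 may show poor facial selectivity and give the 10-epimer. The fallback sets out from 11 and postpones the C10 oxygenation. Under the conditions of step 10 the olefin-bearing bis-epoxy ketone would give hydroxy ketone F5, and under those of step 11 the alcohol F6 (an isolated olefin is inert to both). Epoxidation with m-CPBA/NaHCO3 should occur on the convex α face, guided by hydrogen bonding to the 6α-hydroxyl, to give epoxide F7. An α-hydroxyl cannot open an α-epoxide from the rear, so transannular ether formation is not expected. LiAlH4 would deliver hydride to the secondary carbon C9 and return to the route at 15.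

Further compounds
F1 | step 10 | 4α,5α:7,11-diepoxy-12,13-(isopropylidenedioxy)-1αH-guaiane-6,10α-diol, C6 and C7 epimers | CC1(C)OCC2(CO1)OC23CC[C@@](C)(O)[C@@H]4CC[C@@]5(C)O[C@@]45C3O
F2 | step 10 | 12,13-(isopropylidenedioxy)-1αH,5αH,7αH-guaiane-4α,6,10α,11-tetraol, C6 epimers | CC1(C)OCC(O)(CO1)[C@@H]2CC[C@@](C)(O)[C@@H]3CC[C@@](C)(O)[C@@H]3C2O
F3 | step 8 | (1S)-12,13-(isopropylidenedioxy)guaia-4,7(11),9-trien-6-ol, C6 epimers | CC1(C)OCC(CO1)=C2CC=C(C)[C@@H]3CCC(C)=C3C2O
F4 | step 8 | 4α,5α:7,11-diepoxy-12,13-(isopropylidenedioxy)-1αH-guai-9-en-6-ol, C6 and C7 epimers | CC1(C)OCC2(CO1)OC23CC=C(C)[C@@H]4CC[C@@]5(C)O[C@@]45C3O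
F5 | step 9 | 4α,11-dihydroxy-12,13-(isopropylidenedioxy)-1αH,5αH,7αH-guai-9-en-6-one | CC1(C)OCC(O)(CO1)[C@@H]2CC=C(C)[C@@H]3CC[C@@](C)(O)[C@@H]3C2=O
F6 | step 9 | 12,13-(isopropylidenedioxy)-1αH,5αH,7αH-guai-9-ene-4α,6α,11-triol | CC1(C)OCC(O)(CO1)[C@@H]2CC=C(C)[C@@H]3CC[C@@](C)(O)[C@@H]3[C@H]2O
F7 | step 9 | 9α,10α-epoxy-12,13-(isopropylidenedioxy)-1αH,5αH,7αH-guaiane-4α,6α,11-triol | CC1(C)OCC(O)(CO1)[C@@H]2C[C@H]4O[C@@]4(C)[C@@H]3CC[C@@](C)(O)[C@@H]3[C@H]2O
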